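**Plan**
- Cuts: the oxirane O–CH2 bond and the aryl ester C–O bond are cut first. The benzene ring is then opened at C1–C2, C3–C4 and C4–C5, giving an isopropenyl(methoxy)carbene complex of zerovalent chromium, one of its CO ligands and a terminal alkyne. The alkyne comes from dihydroxyacetone and an ethynyl Grignard reagent.
- Enabling feature: the benzene ring is a hydroquinone with para oxygens (C1 OMe, C4 O-acyl), H on C2 and C5, and CH3 on C6. The quaternary oxirane carbon sits on C3, ortho to the C4 oxygen. This is the 4-methoxyphenol pattern that an alkenyl methoxycarbene, a terminal alkyne and CO assemble.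
- Forward order: the five-carbon alkyne is built and desymmetrised, then fitted with its leaving group and a silyl cap. The benzene ring is grown around the triple bond, and the oxirane ring is closed last.
- Stereochemistry: the single stereocentre comes from lipase hydrolysis of a prochiral diisobutyrate. No later step breaks a bond to it. The freed CH2OH is sulfonylated at once, so acyl migration cannot scramble it.

Key step: step 7

Assumption: the lipase of step 3 is taken to cleave the pro-R arm of the prochiral diester; this sense must be confirmed on the first batch, and the acylation mode given among the fallbacks delivers the opposite sense with the same enzyme.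

Step 1
Reactants: 1 1,3-dihydroxyacetone (commercial dimer, drawn as the monomer)
Product: 2 2-oxopropane-1,3-diyl bis(2-methylpropanoate)
Conditions: (i-PrCO)2O (2.3 equiv), pyridine, DMAP (cat.), CH2Cl2, 0 °C to rt
Reagents that add atoms: isobutyric anhydride, CC(C)C(=O)OC(=O)C(C)C
Why: DMAP-catalysed O-acylation, in which the dimer reverts to the monomeric ketone in pyridine and both primary hydroxyls are esterified, just as in the standard preparation of 1,3-diacetoxyacetone.

Step 2
Reactants: 2 2-oxopropane-1,3-diyl bis(2-methylpropanoate); 3 ethynylmagnesium bromide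
Product: 4 2-ethynyl-2-hydroxypropane-1,3-diyl bis(2-methylpropanoate)
Conditions: 3 (1.1 equiv, 0.5 M in THF), THF, –40 °C; AcOH in THF at –40 °C, then aqueous work-up
Reagents that add atoms: none
Why: Grignard 1,2-addition, in which the ketone flanked by two acyloxymethyl groups is far more electrophilic than the hindered isobutyrates, the weakly basic acetylide adds rather than enolises, and the cold acid quench protonates the magnesium alkoxide before an ester can shift to the tertiary oxygen; the product has two identical arms and is achiral.

Step 3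
Reactants: 4 2-ethynyl-2-hydroxypropane-1,3-diyl bis(2-methylpropanoate)
Product: 5 (2S)-2-hydroxy-2-(hydroxymethyl)but-3-yn-1-yl 2-methylpropanoate
Conditions: Burkholderia cepacia lipase (Amano PS, immobilised), 0.1 M phosphate buffer pH 7, MTBE, 25 °C, stopped after one ester has been cleaved
Reagents that add atoms: none
Why: Lipase-catalysed enantiotopos-selective hydrolysis of a prochiral propane-1,3-diyl diester, a desymmetrisation with close precedent among 2-alkynylglycerol diesters, in which the chiral active site accepts only the pro-R arm and so sets the quaternary centre as S, while any over-hydrolysis should consume the minor enantiomer faster and raise the optical purity.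

Step 4
Reactants: 5 (2S)-2-hydroxy-2-(hydroxymethyl)but-3-yn-1-yl 2-methylpropanoate
Product: 6 (2R)-2-hydroxy-2-{[(4-methylphenyl)sulfonyloxy]methyl}but-3-yn-1-yl 2-methylpropanoate
Conditions: TsCl (1.05 equiv), Et3N (1.1 equiv), Bu2SnO (2 mol %), CH2Cl2, 0 °C, on freshly isolated 5
Reagents that add atoms: p-toluenesulfonyl chloride, Cc1ccc(cc1)S(=O)(=O)Cl
Why: Bu2SnO-catalysed regioselective monosulfonylation of a 1,2-diol through its stannylene acetal, which activates the primary oxygen and leaves the tertiary one alone; capping the last primary hydroxyl ends any chance of racemisation by a 1,3-acyl shift, and the descriptor becomes R only because the sulfonate arm now outranks the ester arm.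

Step 5
Reactants: 6 (2R)-2-hydroxy-2-{[(4-methylphenyl)sulfonyloxy]methyl}but-3-yn-1-yl 2-methylpropanoate
Product: 7 (2R)-2-{[(4-methylphenyl)sulfonyloxy]methyl}-2-(triethylsilyloxy)but-3-yn-1-yl 2-methylpropanoate
Conditions: TESOTf (1.2 equiv), 2,6-lutidine (1.5 equiv), CH2Cl2, –78 to 0 °C
Reagents that add atoms: triethylsilyl triflate, CC[Si](CC)(CC)OS(=O)(=O)C(F)(F)F
Why: Silyl triflate silylation of a tertiary propargylic alcohol with a base too weak and too hindered to trigger oxirane closure, giving a cap that keeps the hydroxyl away from the ketene of step 7.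

Step 6
Reactants: 8 2-bromopropene; 9 chromium hexacarbonyl
Product: 12 pentacarbonyl[methoxy(prop-1-en-2-yl)carbene]chromium, via isopropenyllithium 10 (not isolated), via acylchromate (CO)5Cr=C(OLi)C(CH3)=CH2 11 (not isolated)
Conditions: t-BuLi (2.0 equiv), Et2O, –78 °C; Cr(CO)6, Et2O, 0 °C to rt; MeOTf, CH2Cl2, 0 °C
Reagents that add atoms: methyl triflate, COS(=O)(=O)C(F)(F)F
Why: Fischer carbene synthesis, in which bromine–lithium exchange gives the vinyllithium, this adds to a CO ligand of Cr(CO)6, and the hard methylating agent alkylates the acylmetalate on oxygen.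

Step 7
Reactants: 7 (2R)-2-{[(4-methylphenyl)sulfonyloxy]methyl}-2-(triethylsilyloxy)but-3-yn-1-yl 2-methylpropanoate; 12 pentacarbonyl[methoxy(prop-1-en-2-yl)carbene]chromium
Product: 14 (2R)-2-(2-hydroxy-5-methoxy-4-methylphenyl)-3-[(4-methylphenyl)sulfonyloxy]-2-(triethylsilyloxy)propyl 2-methylpropanoate, via η6-arene Cr(CO)3 complex 13 (not isolated)
Conditions: 12 (1.5 equiv), degassed THF (0.3 M in 7), 50 °C, argon; then air, CH2Cl2, rt, filtration through silica
Reagents that add atoms: none
Why: Thermal loss of a cis CO ligand from 12 opens a site for the terminal alkyne of 7, which inserts into the Cr=C bond (new C1–C2 bond) to give a vinylcarbene, and migration of a CO ligand onto its carbene carbon (new C3–C4 bond) gives a chromium-bound dienylketene. The benzene ring, the only ring closed here, forms by a six-electron electrocyclisation joining the ketene carbon C4 to the isopropenyl CH2 (C5), and enolisation of the cyclohexadienone gives the 4-methoxyphenol as its Cr(CO)3 complex 13, from which air releases 14. This is the Dötz benzannulation in its most reliable form, an alkenyl(methoxy)carbene complex of zerovalent chromium with a terminal alkyne in THF, and both propargylic silyl ethers and tert-alkylacetylenes are known partners. No stereocentre is created: the quaternary carbon sits one bond outside the reacting π system, bears no hydrogen and has every oxygen capped, so its configuration is carried through unchanged, while the planar chirality of 13 disappears on demetallation. The selectivity needed is regiochemical, and it is secured by the steric demand of the alkyne substituent in the vinylcarbene, which places the substituted alkyne carbon next to the CO-derived carbon and the CH terminus next to the carbene carbon, so the side chain lands on C3 beside the C4 hydroxyl; the quaternary group only sharpens this bias. The free phenol and the para methyl ether emerge already differentiated, and the tertiary oxygen is silylated because a free propargylic hydroxyl could intercept the ketene as a β-lactone.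

Step 8
Reactants: 14 (2R)-2-(2-hydroxy-5-methoxy-4-methylphenyl)-3-[(4-methylphenyl)sulfonyloxy]-2-(triethylsilyloxy)propyl 2-methylpropanoate
Product: 15 (2R)-2-{5-methoxy-4-methyl-2-[(2-methylpropanoyl)oxy]phenyl}-3-[(4-methylphenyl)sulfonyloxy]-2-(triethylsilyloxy)propyl 2-methylpropanoate
Conditions: (i-PrCO)2O (1.5 equiv), Et3N, DMAP (10 mol %), CH2Cl2, 0 °C to rt
Reagents that add atoms: isobutyric anhydride, CC(C)C(=O)OC(=O)C(C)C
Why: DMAP-catalysed acylation of the only free hydroxyl, a hindered phenol, which at 0 °C should be much faster than 5-exo attack of the phenoxide on the neopentyl-type sulfonate carbon, so ring closure to a dihydrobenzofuran should not compete.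

Step 9
Reactants: 15 (2R)-2-{5-methoxy-4-methyl-2-[(2-methylpropanoyl)oxy]phenyl}-3-[(4-methylphenyl)sulfonyloxy]-2-(triethylsilyloxy)propyl 2-methylpropanoate
Product: 16 (2R)-2-hydroxy-2-{5-methoxy-4-methyl-2-[(2-methylpropanoyl)oxy]phenyl}-3-[(4-methylphenyl)sulfonyloxy]propyl 2-methylpropanoate
Conditions: HF·pyridine, pyridine, THF, 0 °C to rt
Reagents that add atoms: none
Why: Fluoride-driven Si–O cleavage in a slightly acidic medium, where both esters and the sulfonate are inert and no alkoxide arises that could pick up the neighbouring aryl ester.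

Step 10
Reactants: 16 (2R)-2-hydroxy-2-{5-methoxy-4-methyl-2-[(2-methylpropanoyl)oxy]phenyl}-3-[(4-methylphenyl)sulfonyloxy]propyl 2-methylpropanoate
Product: 17 [(2S)-2-{5-methoxy-4-methyl-2-[(2-methylpropanoyl)oxy]phenyl}oxiran-2-yl]methyl 2-methylpropanoate
Conditions: Cs2CO3 (1.5 equiv, dry), MeCN, 0 °C to rt
Reagents that add atoms: none
Why: Intramolecular Williamson etherification (3-exo-tet), in which the tertiary alkoxide displaces the primary tosylate with help from the Thorpe–Ingold effect of the fully substituted carbon, using a non-nucleophilic carbonate in an aprotic solvent as for glycidyl esters so that neither ester is solvolysed; no bond to the stereocentre is touched, and the descriptor returns to S through the priority change alone.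

**Compound list**
1 | 1,3-dihydroxyacetone (sold as its dimer) | OCC(=O)CO | starting material
2 | 2-oxopropane-1,3-diyl bis(2-methylpropanoate) | CC(C)C(=O)OCC(=O)COC(=O)C(C)C | intermediate
3 | ethynylmagnesium bromide | C#C[Mg]Br | starting material
4 | 2-ethynyl-2-hydroxypropane-1,3-diyl bis(2-methylpropanoate) | C#CC(O)(COC(=O)C(C)C)COC(=O)C(C)C | intermediate
5 | (2S)-2-hydroxy-2-(hydroxymethyl)but-3-yn-1-yl 2-methylpropanoate | C#C[C@@](O)(COC(=O)C(C)C)CO | intermediate
6 | (2R)-2-hydroxy-2-{[(4-methylphenyl)sulfonyloxy]methyl}but-3-yn-1-yl 2-methylpropanoate | C#C[C@@](O)(COC(=O)C(C)C)COS(=O)(=O)c1ccc(C)cc1 | intermediate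
7 | (2R)-2-{[(4-methylphenyl)sulfonyloxy]methyl}-2-(triethylsilyloxy)but-3-yn-1-yl 2-methylpropanoate | C#C[C@@](O[Si](CC)(CC)CC)(COC(=O)C(C)C)COS(=O)(=O)c1ccc(C)cc1 | intermediate
8 | 2-bromopropene | CC(Br)=C | starting material
9 | chromium hexacarbonyl | O=C=[Cr](=C=O)(=C=O)(=C=O)(=C=O)=C=O | starting material
10 | isopropenyllithium | [Li]C(C)=C | intermediate
11 | lithium acylchromate (CO)5Cr=C(OLi)C(CH3)=CH2 | [Li+].[O-]C(C(C)=C)=[Cr](=C=O)(=C=O)(=C=O)(=C=O)=C=O | intermediate
12 | pentacarbonyl[methoxy(prop-1-en-2-yl)carbene]chromium | COC(C(C)=C)=[Cr](=C=O)(=C=O)(=C=O)(=C=O)=C=O | intermediate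
13 | tricarbonylchromium complex of 14, Cr(CO)3 bound η6 to the new benzene ring, mixture of planar diastereomers | COc1cc([C@@](O[Si](CC)(CC)CC)(COC(=O)C(C)C)COS(=O)(=O)c2ccc(C)cc2)c(O)cc1C.O=C=[Cr](=C=O)=C=O | intermediate
14 | (2R)-2-(2-hydroxy-5-methoxy-4-methylphenyl)-3-[(4-methylphenyl)sulfonyloxy]-2-(triethylsilyloxy)propyl 2-methylpropanoate | COc1cc([C@@](O[Si](CC)(CC)CC)(COC(=O)C(C)C)COS(=O)(=O)c2ccc(C)cc2)c(O)cc1C | intermediate
15 | (2R)-2-{5-methoxy-4-methyl-2-[(2-methylpropanoyl)oxy]phenyl}-3-[(4-methylphenyl)sulfonyloxy]-2-(triethylsilyloxy)propyl 2-methylpropanoate | COc1cc([C@@](O[Si](CC)(CC)CC)(COC(=O)C(C)C)COS(=O)(=O)c2ccc(C)cc2)c(OC(=O)C(C)C)cc1C | intermediate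
16 | (2R)-2-hydroxy-2-{5-methoxy-4-methyl-2-[(2-methylpropanoyl)oxy]phenyl}-3-[(4-methylphenyl)sulfonyloxy]propyl 2-methylpropanoate | COc1cc([C@@](O)(COC(=O)C(C)C)COS(=O)(=O)c2ccc(C)cc2)c(OC(=O)C(C)C)cc1C | intermediate
17 | [(2S)-2-{5-methoxy-4-methyl-2-[(2-methylpropanoyl)oxy]phenyl}oxiran-2-yl]methyl 2-methylpropanoate | COc1cc([C@@]2(COC(=O)C(C)C)CO2)c(OC(=O)C(C)C)cc1C | target

**Step count:** 10 steps in total. The longest linear sequence is 9 steps (steps 1–5, then 7–10). Step 6 is the one-step side branch.

**Steps most likely to fail**

Step 7.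
- Risk: alkyne uptake and insertion may be sluggish next to an acyclic quaternary carbon with three large arms. Thermal decay of the carbene complex, or diversion of the vinylketene before electrocyclisation, could then win.
- Fallback: keep the same ring construction, tie two arms back in a five-membered ketal, and add the leaving group after the arene is made.
- It sets out from 5. 2,2-Dimethoxypropane and catalytic PPTS in CH2Cl2 should give [(4S)-4-ethynyl-2,2-dimethyl-1,3-dioxolan-4-yl]methyl 2-methylpropanoate F1.
- Heating F1 with 12 in THF should lead through the η6-arene Cr(CO)3 complex F2. After exposure to air this should give [(4S)-4-(2-hydroxy-5-methoxy-4-methylphenyl)-2,2-dimethyl-1,3-dioxolan-4-yl]methyl 2-methylpropanoate F3.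
- Isobutyric anhydride, Et3N and DMAP should convert the phenol into [(4S)-4-{5-methoxy-4-methyl-2-[(2-methylpropanoyl)oxy]phenyl}-2,2-dimethyl-1,3-dioxolan-4-yl]methyl 2-methylpropanoate F4.
- Aqueous AcOH at 40 °C should release (2S)-2,3-dihydroxy-2-{5-methoxy-4-methyl-2-[(2-methylpropanoyl)oxy]phenyl}propyl 2-methylpropanoate F5.
- Immediate Bu2SnO-catalysed tosylation of the primary hydroxyl of F5 brings the material back to the route at 16.

Step 10.
- Risk: the aryl isobutyryl group may transfer to the tertiary alkoxide through a six-membered transition state, in competition with oxirane closure. The liberated phenoxide would then attack the sulfonate carbon.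
- Fallback: reverse the order, so that no aryl ester is present when the alkoxide is formed.
- It sets out from 14. HF·pyridine should give (2R)-2-hydroxy-2-(2-hydroxy-5-methoxy-4-methylphenyl)-3-[(4-methylphenyl)sulfonyloxy]propyl 2-methylpropanoate F6.
- NaH (2.2 equiv) in THF at 0 °C forms the phenoxide–alkoxide dianion. Its alkoxide should close the three-membered ring far faster than the phenoxide can reach the neopentyl-type carbon in a 5-exo mode. This should give sodium 4-methoxy-5-methyl-2-[(2S)-2-{[(2-methylpropanoyl)oxy]methyl}oxiran-2-yl]phenolate F7.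
- F7 is acylated in the same flask with isobutyryl chloride at low temperature, which returns to the route at 17.

Step 3.
- Risk: the enzyme may show the wrong sense or too low a level of enantiotopic discrimination. Turnover of the α-branched ester may also be slow enough for acyl migration in water to erode optical purity.
- Fallback: change from hydrolysis to acylation in an organic solvent.
- It sets out from 4, which is methanolysed (catalytic K2CO3, MeOH) to 2-ethynylpropane-1,2,3-triol F8.
- The triol is mono-acylated with vinyl isobutyrate and the same lipase in MTBE. The enzyme addresses the same arm in both directions, so this mode gives the mirror-image selectivity of the hydrolysis, and the acyl donor is irreversible. It returns to the route at 5.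

**Further compounds**
F1 | step 7 | [(4S)-4-ethynyl-2,2-dimethyl-1,3-dioxolan-4-yl]methyl 2-methylpropanoate | C#C[C@@]1(COC(=O)C(C)C)COC(C)(C)O1
F2 | step 7 | tricarbonylchromium complex of F3, Cr(CO)3 bound η6 to the new benzene ring | COc1cc([C@@]2(COC(=O)C(C)C)COC(C)(C)O2)c(O)cc1C.O=C=[Cr](=C=O)=C=O
F3 | step 7 | [(4S)-4-(2-hydroxy-5-methoxy-4-methylphenyl)-2,2-dimethyl-1,3-dioxolan-4-yl]methyl 2-methylpropanoate | COc1cc([C@@]2(COC(=O)C(C)C)COC(C)(C)O2)c(O)cc1C
F4 | step 7 | [(4S)-4-{5-methoxy-4-methyl-2-[(2-methylpropanoyl)oxy]phenyl}-2,2-dimethyl-1,3-dioxolan-4-yl]methyl 2-methylpropanoate | COc1cc([C@@]2(COC(=O)C(C)C)COC(C)(C)O2)c(OC(=O)C(C)C)cc1C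
F5 | step 7 | (2S)-2,3-dihydroxy-2-{5-methoxy-4-methyl-2-[(2-methylpropanoyl)oxy]phenyl}propyl 2-methylpropanoate | COc1cc([C@@](O)(COC(=O)C(C)C)CO)c(OC(=O)C(C)C)cc1C
F6 | step 10 | (2R)-2-hydroxy-2-(2-hydroxy-5-methoxy-4-methylphenyl)-3-[(4-methylphenyl)sulfonyloxy]propyl 2-methylpropanoate | COc1cc([C@@](O)(COC(=O)C(C)C)COS(=O)(=O)c2ccc(C)cc2)c(O)cc1C
F7 | step 10 | sodium 4-methoxy-5-methyl-2-[(2S)-2-{[(2-methylpropanoyl)oxy]methyl}oxiran-2-yl]phenolate | [Na+].COc1cc([C@@]2(COC(=O)C(C)C)CO2)c([O-])cc1C
F8 | step 3 | 2-ethynylpropane-1,2,3-triol | C#CC(O)(CO)CO
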